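**Retrosynthetic overview**
1. Labels: central ring C1 (methyl-bearing), C2 (=CH), C3 (bears ring A), C4 (bears the ring-B aroyl group), C5 (bears ring C), C6 (CH2). Ring A is the styryl-substituted resorcinol ring and ring D the 3,5-dioxygenated ring of the stilbene.
2. Last operations: global O-deprotection, preceded by a Heck reaction of a ring-A bromide with 3,5-diacetoxystyrene to make the (E)-stilbene.
3. The cyclohexene is the only ring that is built (the four arenes are bought). It comes from a formal [5+1] annulation of a ring-A benzaldehyde (C3) with an open C4–C5–C6–C1=C2 chain carrying a silyl enol ether at C4 and a (Z)-vinylsilane at C2; C3–C4 forms first (aldol), then the ring closes at C2–C3.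
4. Enabling feature: C3 is benzylic to ring A, whose oxygen atoms ortho and para to C3 stabilize a cation there, and it lies between the enolizable C4 (alpha to the ring-B ketone) and the C1=C2 alkene, so an aldehyde carbon can accept two carbon nucleophiles in turn.
5. Chain: C5 is set by rhodium-catalysed asymmetric 1,4-addition of a ring-C boronic acid to an (E)-enone (alkenylzirconocene plus ring-B acid chloride); the (Z)-vinylsilane comes from propargyl alcohol by anti-carbomagnesiation and a retro-Brook shift.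

Key step: step 13

Remark: TBS = tert-butyldimethylsilyl; the ring-D phenols are carried as acetates because 3,5-diacetoxystyrene is taken as commercially available, all other phenols as TBS ethers.

Step 1
Reactants: 1 prop-2-yn-1-ol (propargyl alcohol)
Product: 3 (Z)-3-iodo-2-methylprop-2-en-1-ol, via dimagnesium alkenyl alkoxide 2 (not isolated)
Conditions: MeMgBr (3 equiv), CuI (10 mol %), THF/Et2O, −10 → 23 °C; then I2, −60 → 0 °C
Reagents that add atoms: methylmagnesium bromide, C[Mg]Br; iodine, II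
Why: Copper-catalysed anti-carbomagnesiation of the propargylic alkoxide puts methyl on C2 and magnesium on C3 cis to the CH2O group (five-membered chelate), and iodinolysis with retention fixes the (Z)-geometry.

Step 2
Reactants: 3 (Z)-3-iodo-2-methylprop-2-en-1-ol
Product: 6 (Z)-2-methyl-3-(trimethylsilyl)prop-2-en-1-ol, via trimethylsilyl ether 4 (not isolated), via vinyllithium 5 (not isolated)
Conditions: n-BuLi (1.0 equiv), THF, −78 °C; TMSCl (1.05 equiv); t-BuLi (2.1 equiv), −78 → −20 °C; aq. NH4Cl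
Reagents that add atoms: chlorotrimethylsilane, C[Si](C)(C)Cl
Why: O-silylation, iodine–lithium exchange with retention and a retro-[1,4]-Brook rearrangement (oxygen-to-carbon silyl shift, possible because lithium is cis to the CH2OSiMe3 group) should give the (Z)-vinylsilane.

Step 3
Reactants: 6 (Z)-2-methyl-3-(trimethylsilyl)prop-2-en-1-ol
Product: 7 (Z)-(3-bromo-2-methylprop-1-en-1-yl)trimethylsilane
Conditions: CBr4, PPh3, CH2Cl2, 0 °C
Reagents that add atoms: carbon tetrabromide, BrC(Br)(Br)Br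
Why: Appel reaction, an SN2 displacement at the primary allylic carbon under non-acidic conditions that leaves the vinylsilane geometry untouched.

Step 4
Reactants: 7 (Z)-(3-bromo-2-methylprop-1-en-1-yl)trimethylsilane
Product: 8 (Z)-trimethyl(2-methylpent-1-en-4-yn-1-yl)silane
Conditions: HC≡CMgBr (1.5 equiv), CuCl (10 mol %), THF, 0 → 40 °C
Reagents that add atoms: ethynylmagnesium bromide, C#C[Mg]Br
Why: Copper-catalysed coupling of an alkynyl Grignard reagent with a primary allylic bromide, expected at the unhindered CH2 terminus and not at the silyl-bearing carbon.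

Step 5
Reactants: 9 2,4-dihydroxybenzoic acid
Product: 10 TBS 2,4-bis[(TBS)oxy]benzoate
Conditions: TBSCl (3.5 equiv), imidazole, DMF, 40 °C
Reagents that add atoms: tert-butyldimethylsilyl chloride, CC(C)(C)[Si](C)(C)Cl
Why: Imidazole-promoted silylation of both phenols and the carboxylic acid.

Step 6
Reactants: 10 TBS 2,4-bis[(TBS)oxy]benzoate
Product: 11 2,4-bis[(TBS)oxy]benzoyl chloride
Conditions: (COCl)2 (1.2 equiv), DMF (cat.), CH2Cl2, 0 → 23 °C
Reagents that add atoms: oxalyl chloride, O=C(Cl)C(=O)Cl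
Why: Conversion of a silyl ester into the acid chloride by the chloroiminium species from oxalyl chloride and DMF, under neutral conditions that spare the aryl silyl ethers.

Step 7
Reactants: 8 (Z)-trimethyl(2-methylpent-1-en-4-yn-1-yl)silane; 11 2,4-bis[(TBS)oxy]benzoyl chloride
Product: 13 (2E,5Z)-1-{2,4-bis[(TBS)oxy]phenyl}-5-methyl-6-(trimethylsilyl)hexa-2,5-dien-1-one, via alkenylzirconocene 12 (not isolated)
Conditions: Cp2Zr(H)Cl (1.1 equiv), THF, 23 °C; then 11, CuBr·SMe2 (10 mol %), 23 °C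
Reagents that add atoms: none
Why: Syn-hydrozirconation of the terminal alkyne (the trisubstituted vinylsilane is inert) gives the (E)-alkenylzirconocene, and copper-catalysed acylation with retention gives the (E)-enone.

Step 8
Reactants: 14 4-bromobenzene-1,3-diol (4-bromoresorcinol)
Product: 15 1-bromo-2,4-bis[(TBS)oxy]benzene
Conditions: TBSCl (2.4 equiv), imidazole, DMF, 23 °C
Reagents that add atoms: tert-butyldimethylsilyl chloride, CC(C)(C)[Si](C)(C)Cl
Why: Imidazole-promoted silylation of both phenols.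

Step 9
Reactants: 15 1-bromo-2,4-bis[(TBS)oxy]benzene
Product: 18 {2,4-bis[(TBS)oxy]phenyl}boronic acid, via aryllithium 16 (not isolated), via diisopropyl boronate 17 (not isolated)
Conditions: B(Oi-Pr)3 (1.3 equiv), THF/toluene, −78 °C, n-BuLi (1.1 equiv) added last; aq. NH4Cl, 0 °C
Reagents that add atoms: triisopropyl borate, CC(C)OB(OC(C)C)OC(C)C; water, O
Why: Bromine–lithium exchange with in situ borate trapping (which should outpace the ortho oxygen-to-carbon silyl shift of the aryllithium), followed by mild hydrolysis.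

Step 10
Reactants: 13 (2E,5Z)-1-{2,4-bis[(TBS)oxy]phenyl}-5-methyl-6-(trimethylsilyl)hexa-2,5-dien-1-one; 18 {2,4-bis[(TBS)oxy]phenyl}boronic acid
Product: 19 (3S,5Z)-1,3-bis{2,4-bis[(TBS)oxy]phenyl}-5-methyl-6-(trimethylsilyl)hex-5-en-1-one
Conditions: [Rh(OH)(cod)]2 (2.5 mol %), (R)-BINAP (5.5 mol %), 18 (2.5 equiv), dioxane/H2O (10:1), 40 °C
Reagents that add atoms: none
Why: Hayashi–Miyaura reaction (rhodium-catalysed asymmetric 1,4-addition of an arylboronic acid to an (E)-enone) in which the BINAP–rhodium–aryl species selects the enone face and so sets C5; (R)-BINAP is expected to give the (S)-centre by the accepted model for acyclic (E)-enones, and the antipodal ligand would be used should the sense prove opposite.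

Step 11
Reactants: 19 (3S,5Z)-1,3-bis{2,4-bis[(TBS)oxy]phenyl}-5-methyl-6-(trimethylsilyl)hex-5-en-1-one
Product: 20 {[(1Z,3S,5Z)-1,3-bis{2,4-bis[(TBS)oxy]phenyl}-5-methyl-6-(trimethylsilyl)hexa-1,5-dien-1-yl]oxy}trimethylsilane
Conditions: TMSOTf (1.2 equiv), Et3N (1.5 equiv), CH2Cl2, 0 °C; pentane, filtration
Reagents that add atoms: trimethylsilyl trifluoromethanesulfonate, C[Si](C)(C)OS(=O)(=O)C(F)(F)F
Why: Soft enolization and O-silylation on the only enolizable side of the aryl ketone gives the (Z)-silyl enol ether without touching C5.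

Step 12
Reactants: 21 5-bromo-2,4-dihydroxybenzaldehyde
Product: 22 5-bromo-2,4-bis[(TBS)oxy]benzaldehyde
Conditions: TBSCl (2.4 equiv), imidazole, DMF, 23 °C
Reagents that add atoms: tert-butyldimethylsilyl chloride, CC(C)(C)[Si](C)(C)Cl
Why: Imidazole-promoted silylation of both phenols.

Step 13
Reactants: 20 {[(1Z,3S,5Z)-1,3-bis{2,4-bis[(TBS)oxy]phenyl}-5-methyl-6-(trimethylsilyl)hexa-1,5-dien-1-yl]oxy}trimethylsilane; 22 5-bromo-2,4-bis[(TBS)oxy]benzaldehyde
Product: 25 {2,4-bis[(TBS)oxy]phenyl}[(1R,2R,6S)-2-{5-bromo-2,4-bis[(TBS)oxy]phenyl}-6-{2,4-bis[(TBS)oxy]phenyl}-4-methylcyclohex-3-en-1-yl]methanone (all-trans), via aldol silyl ether 23 (not isolated), via C4-epimer 24 (not isolated)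
Conditions: 22 (1.1 equiv), TMSOTf (0.3 equiv), 2,6-di-tert-butyl-4-methylpyridine (0.1 equiv), CH2Cl2, −78 → −20 °C; then DBU (2 equiv), 23 °C
Reagents that add atoms: none
Why: Proposed new method: catalytic TMSOTf should first mediate a Mukaiyama aldol addition of the silyl enol ether to the aldehyde at −78 °C (C3–C4 bond, 23) and on warming ionize the benzylic C3–OSiMe3 group, because the two silyloxy oxygens of ring A ortho and para to C3 stabilize the cation as a quinone-methide-like species; the (Z)-vinylsilane then attacks with its silicon-bearing carbon C2 and loses the silyl group, so that the aldehyde carbon serves as a 1,1-dielectrophile in a formal [5+1] annulation whose only co-product is hexamethyldisiloxane. The closest known reaction types are the Mukaiyama aldol reaction, the Lewis-acid-promoted twofold addition of silyl nucleophiles to electron-rich benzaldehydes and the vinylsilane-terminated cation cyclization in its endocyclic mode; their merger on a benzylic cation that carries an acidic alpha-keto hydrogen is not established. The cyclohexene closes by 6-endo-trig attack of the alkene on the cation (exo with respect to the cation carbon), and ipso substitution with retention puts the double bond at C1=C2 only, for which silicon must be cis to the C6 chain. C3 is controlled by the C5 stereocentre through a chair-like transition state with ring A and ring C both pseudo-equatorial (3,5-cis); C4 should arise trans to ring C already in the aldol step (attack anti to the C5 aryl group under allylic 1,3-strain control), and DBU then equilibrates any C4 epimer 24 to the all-equatorial 25 via the enolate. The step needs the aldol to be complete before ionization (staged warming, slight excess of aldehyde) so that free enol ether does not intercept the cation, and it needs ring closure to outrun loss of the C4 proton (enone formation) and capture by the ortho-silyloxy oxygen of ring B; a medium free of unhindered base, the intramolecular beta-silicon-stabilized alkene terminus and full silyl protection of the phenols are meant to secure this.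

Step 14
Reactants: 25 all-trans ring-A bromide; 26 5-ethenyl-1,3-phenylene diacetate (3,5-diacetoxystyrene)
Product: 27 5-[(E)-2-{5-[(1R,5S,6R)-6-{2,4-bis[(TBS)oxy]benzoyl}-5-{2,4-bis[(TBS)oxy]phenyl}-3-methylcyclohex-2-en-1-yl]-2,4-bis[(TBS)oxy]phenyl}ethenyl]-1,3-phenylene diacetate (25 with the ring-A bromine replaced by the (E)-3,5-diacetoxystyryl group)
Conditions: 26 (1.5 equiv), Pd(P(t-Bu)3)2 (5 mol %), Cy2NMe (1.5 equiv), dioxane, 80 °C
Reagents that add atoms: none
Why: Mizoroki–Heck reaction in which syn-insertion and beta-hydride elimination give the (E)-stilbene, while the trisubstituted ring alkene is too hindered to insert and the ring stereocentres are not involved.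

Step 15
Reactants: 27 hexa-TBS diacetate of the target
Product: 28 (2,4-dihydroxyphenyl)[(1R,2R,6S)-2-{5-[(E)-2-(3,5-dihydroxyphenyl)ethenyl]-2,4-dihydroxyphenyl}-6-(2,4-dihydroxyphenyl)-4-methylcyclohex-3-en-1-yl]methanone (CNP0327388.2)
Conditions: K2CO3, MeOH/THF (degassed, argon), 0 → 23 °C; then AcOH
Reagents that add atoms: none
Why: Base-mediated methanolysis cleaves the two aryl acetates and the six aryl silyl ethers in one operation; no stereocentre is touched, C4 being already in its thermodynamic configuration.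

**Compound list**
1 | prop-2-yn-1-ol | C#CCO | starting material
2 | bromomagnesium (Z)-3-(bromomagnesio)-2-methylprop-2-en-1-olate | Br[Mg]/C=C(C)\CO[Mg]Br | intermediate (not isolated)
3 | (Z)-3-iodo-2-methylprop-2-en-1-ol | I/C=C(C)\CO | intermediate
4 | (Z)-[(3-iodo-2-methylprop-2-en-1-yl)oxy]trimethylsilane | I/C=C(C)\CO[Si](C)(C)C | intermediate (not isolated)
5 | (Z)-{2-methyl-3-[(trimethylsilyl)oxy]prop-1-en-1-yl}lithium | [Li]/C=C(C)\CO[Si](C)(C)C | intermediate (not isolated)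
6 | (Z)-2-methyl-3-(trimethylsilyl)prop-2-en-1-ol | C[Si](C)(C)/C=C(C)\CO | intermediate
7 | (Z)-(3-bromo-2-methylprop-1-en-1-yl)trimethylsilane | C[Si](C)(C)/C=C(C)\CBr | intermediate
8 | (Z)-trimethyl(2-methylpent-1-en-4-yn-1-yl)silane | C[Si](C)(C)/C=C(C)\CC#C | intermediate
9 | 2,4-dihydroxybenzoic acid | OC(=O)c1ccc(O)cc1O | starting material
10 | TBS 2,4-bis[(TBS)oxy]benzoate | CC(C)(C)[Si](C)(C)OC(=O)c1ccc(O[Si](C)(C)C(C)(C)C)cc1O[Si](C)(C)C(C)(C)C | intermediate
11 | 2,4-bis[(TBS)oxy]benzoyl chloride | O=C(Cl)c1ccc(O[Si](C)(C)C(C)(C)C)cc1O[Si](C)(C)C(C)(C)C | intermediate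
12 | chlorobis(cyclopentadienyl)[(1E,4Z)-4-methyl-5-(trimethylsilyl)penta-1,4-dien-1-yl]zirconium | C[Si](C)(C)/C=C(C)\C/C=C/[Zr](Cl)(C1C=CC=C1)C1C=CC=C1 | intermediate (not isolated)
13 | (2E,5Z)-1-{2,4-bis[(TBS)oxy]phenyl}-5-methyl-6-(trimethylsilyl)hexa-2,5-dien-1-one | C[Si](C)(C)/C=C(C)\C/C=C/C(=O)c1ccc(O[Si](C)(C)C(C)(C)C)cc1O[Si](C)(C)C(C)(C)C | intermediate
14 | 4-bromobenzene-1,3-diol | Oc1ccc(Br)c(O)c1 | starting material
15 | 1-bromo-2,4-bis[(TBS)oxy]benzene | Brc1ccc(O[Si](C)(C)C(C)(C)C)cc1O[Si](C)(C)C(C)(C)C | intermediate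
16 | {2,4-bis[(TBS)oxy]phenyl}lithium | [Li]c1ccc(O[Si](C)(C)C(C)(C)C)cc1O[Si](C)(C)C(C)(C)C | intermediate (not isolated)
17 | diisopropyl {2,4-bis[(TBS)oxy]phenyl}boronate | CC(C)OB(OC(C)C)c1ccc(O[Si](C)(C)C(C)(C)C)cc1O[Si](C)(C)C(C)(C)C | intermediate (not isolated)
18 | {2,4-bis[(TBS)oxy]phenyl}boronic acid | OB(O)c1ccc(O[Si](C)(C)C(C)(C)C)cc1O[Si](C)(C)C(C)(C)C | intermediate
19 | (3S,5Z)-1,3-bis{2,4-bis[(TBS)oxy]phenyl}-5-methyl-6-(trimethylsilyl)hex-5-en-1-one | C[Si](C)(C)/C=C(C)\C[C@@H](CC(=O)c1ccc(O[Si](C)(C)C(C)(C)C)cc1O[Si](C)(C)C(C)(C)C)c1ccc(O[Si](C)(C)C(C)(C)C)cc1O[Si](C)(C)C(C)(C)C | intermediate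
20 | {[(1Z,3S,5Z)-1,3-bis{2,4-bis[(TBS)oxy]phenyl}-5-methyl-6-(trimethylsilyl)hexa-1,5-dien-1-yl]oxy}trimethylsilane | C[Si](C)(C)/C=C(C)\C[C@@H](/C=C(\O[Si](C)(C)C)c1ccc(O[Si](C)(C)C(C)(C)C)cc1O[Si](C)(C)C(C)(C)C)c1ccc(O[Si](C)(C)C(C)(C)C)cc1O[Si](C)(C)C(C)(C)C | intermediate
21 | 5-bromo-2,4-dihydroxybenzaldehyde | O=Cc1cc(Br)c(O)cc1O | starting material
22 | 5-bromo-2,4-bis[(TBS)oxy]benzaldehyde | O=Cc1cc(Br)c(O[Si](C)(C)C(C)(C)C)cc1O[Si](C)(C)C(C)(C)C | intermediate
23 | (3S,5Z)-2-[{5-bromo-2,4-bis[(TBS)oxy]phenyl}(trimethylsilyloxy)methyl]-1,3-bis{2,4-bis[(TBS)oxy]phenyl}-5-methyl-6-(trimethylsilyl)hex-5-en-1-one (diastereomer mixture at C2 and at the silyloxy-bearing carbon) | C[Si](C)(C)/C=C(C)\C[C@@H](C(C(O[Si](C)(C)C)c1cc(Br)c(O[Si](C)(C)C(C)(C)C)cc1O[Si](C)(C)C(C)(C)C)C(=O)c1ccc(O[Si](C)(C)C(C)(C)C)cc1O[Si](C)(C)C(C)(C)C)c1ccc(O[Si](C)(C)C(C)(C)C)cc1O[Si](C)(C)C(C)(C)C | intermediate (not isolated)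
24 | {2,4-bis[(TBS)oxy]phenyl}[(1S,2R,6S)-2-{5-bromo-2,4-bis[(TBS)oxy]phenyl}-6-{2,4-bis[(TBS)oxy]phenyl}-4-methylcyclohex-3-en-1-yl]methanone (C4 epimer, aroyl cis to both aryl groups) | CC1=C[C@@H](c2cc(Br)c(O[Si](C)(C)C(C)(C)C)cc2O[Si](C)(C)C(C)(C)C)[C@@H](C(=O)c2ccc(O[Si](C)(C)C(C)(C)C)cc2O[Si](C)(C)C(C)(C)C)[C@@H](c2ccc(O[Si](C)(C)C(C)(C)C)cc2O[Si](C)(C)C(C)(C)C)C1 | intermediate (not isolated; minor epimer, equilibrated in the flask)
25 | {2,4-bis[(TBS)oxy]phenyl}[(1R,2R,6S)-2-{5-bromo-2,4-bis[(TBS)oxy]phenyl}-6-{2,4-bis[(TBS)oxy]phenyl}-4-methylcyclohex-3-en-1-yl]methanone (all-trans) | CC1=C[C@@H](c2cc(Br)c(O[Si](C)(C)C(C)(C)C)cc2O[Si](C)(C)C(C)(C)C)[C@H](C(=O)c2ccc(O[Si](C)(C)C(C)(C)C)cc2O[Si](C)(C)C(C)(C)C)[C@@H](c2ccc(O[Si](C)(C)C(C)(C)C)cc2O[Si](C)(C)C(C)(C)C)C1 | intermediate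
26 | 5-ethenyl-1,3-phenylene diacetate | C=Cc1cc(OC(C)=O)cc(OC(C)=O)c1 | starting material
27 | 5-[(E)-2-{5-[(1R,5S,6R)-6-{2,4-bis[(TBS)oxy]benzoyl}-5-{2,4-bis[(TBS)oxy]phenyl}-3-methylcyclohex-2-en-1-yl]-2,4-bis[(TBS)oxy]phenyl}ethenyl]-1,3-phenylene diacetate | CC1=C[C@@H](c2cc(/C=C/c3cc(OC(C)=O)cc(OC(C)=O)c3)c(O[Si](C)(C)C(C)(C)C)cc2O[Si](C)(C)C(C)(C)C)[C@H](C(=O)c2ccc(O[Si](C)(C)C(C)(C)C)cc2O[Si](C)(C)C(C)(C)C)[C@@H](c2ccc(O[Si](C)(C)C(C)(C)C)cc2O[Si](C)(C)C(C)(C)C)C1 | intermediate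
28 | (2,4-dihydroxyphenyl)[(1R,2R,6S)-2-{5-[(E)-2-(3,5-dihydroxyphenyl)ethenyl]-2,4-dihydroxyphenyl}-6-(2,4-dihydroxyphenyl)-4-methylcyclohex-3-en-1-yl]methanone | CC1=C[C@@H](c2cc(/C=C/c3cc(O)cc(O)c3)c(O)cc2O)[C@H](C(=O)c2ccc(O)cc2O)[C@@H](c2ccc(O)cc2O)C1 | target

**Step count and risks**
Total step count: 15. Longest linear sequence: 10 steps (steps 1, 2, 3, 4, 7, 10, 11, 13, 14, 15).

Steps most likely to fail:

1. Step 13 (proposed method). After ionization the benzylic cation may shed the C4 proton and give the conjugated enone faster than the vinylsilane captures it, or the second ionization may need temperatures at which protodesilylation of the vinylsilane sets in. Fallback with known chemistry (biomimetic Diels–Alder route), setting out from 22 and coming back at 25: Horner–Wadsworth–Emmons olefination of 22 with diethyl (2-methylprop-2-en-1-yl)phosphonate would give the diene 1-bromo-2,4-bis[(TBS)oxy]-5-[(E)-3-methylbuta-1,3-dien-1-yl]benzene F1. Separately, 2,4-dihydroxyacetophenone would be monosilylated to 1-{2-hydroxy-4-[(TBS)oxy]phenyl}ethanone F2 and 2,4-dihydroxybenzaldehyde bis-silylated to 2,4-bis[(TBS)oxy]benzaldehyde F3, and the two condensed under amine-mediated Claisen–Schmidt conditions to the 2'-hydroxychalcone (E)-3-{2,4-bis[(TBS)oxy]phenyl}-1-{2-hydroxy-4-[(TBS)oxy]phenyl}prop-2-en-1-one F4. An asymmetric Diels–Alder reaction of F1 with F4 mediated by a chiral boron complex of BINOL (a known reaction of 2'-hydroxychalcones; BINOL antipode matched to the required adduct) would give, after separation from the endo isomer, the exo adduct (1R,2R,6S)-configured 2'-hydroxy ketone F5. Silylation of its free phenol (TBSOTf, 2,6-lutidine) rejoins the route at 25.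

2. Step 10. Slow aryl transfer from the ortho-silyloxy boronic acid may let protodeboronation and hydroxide-induced isomerization of the skipped dienone compete, and enantiofacial control may erode. Fallback, setting out from 8 and 11 and coming back at 19: acylative Sonogashira coupling of 8 with 11 (PdCl2(PPh3)2, CuI, Et3N) would give the ynone (Z)-1-{2,4-bis[(TBS)oxy]phenyl}-5-methyl-6-(trimethylsilyl)hex-5-en-2-yn-1-one F6. Syn-hydroarylation of F6 with 18 under an achiral rhodium catalyst ([Rh(OH)(cod)]2, dioxane/H2O) would give the beta-aryl enone (2E,5Z)-1,3-bis{2,4-bis[(TBS)oxy]phenyl}-5-methyl-6-(trimethylsilyl)hexa-2,5-dien-1-one F7. A copper hydride-catalysed asymmetric 1,4-reduction (Cu(OAc)2, DTBM-SEGPHOS antipode matched to the (3S) product, polymethylhydrosiloxane, t-BuOH) moves the enantio-determining event to hydride delivery and gives 19.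

3. Step 14. Insertion of the styrene into the hindered, electron-rich arylpalladium species may be slow, so that silyl ether loss or regioisomeric insertion competes at the temperature required. Fallback, setting out from 25 and coming back at 27: Stille vinylation of 25 (tributyl(vinyl)stannane, Pd(PPh3)4, toluene) would give the styrene {2,4-bis[(TBS)oxy]phenyl}[(1R,2R,6S)-2-{2,4-bis[(TBS)oxy]-5-ethenylphenyl}-6-{2,4-bis[(TBS)oxy]phenyl}-4-methylcyclohex-3-en-1-yl]methanone F8. Olefin cross-metathesis of F8 with 26 (second-generation Hoveyda–Grubbs catalyst, CH2Cl2, 40 °C), in which the trisubstituted ring alkene should not take part, would give the (E)-stilbene 27.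

**Further compounds**
F1 | step 13 | 1-bromo-2,4-bis[(TBS)oxy]-5-[(E)-3-methylbuta-1,3-dien-1-yl]benzene | C=C(C)/C=C/c1cc(Br)c(O[Si](C)(C)C(C)(C)C)cc1O[Si](C)(C)C(C)(C)C
F2 | step 13 | 1-{2-hydroxy-4-[(TBS)oxy]phenyl}ethanone | CC(=O)c1ccc(O[Si](C)(C)C(C)(C)C)cc1O
F3 | step 13 | 2,4-bis[(TBS)oxy]benzaldehyde | O=Cc1ccc(O[Si](C)(C)C(C)(C)C)cc1O[Si](C)(C)C(C)(C)C
F4 | step 13 | (E)-3-{2,4-bis[(TBS)oxy]phenyl}-1-{2-hydroxy-4-[(TBS)oxy]phenyl}prop-2-en-1-one | O=C(/C=C/c1ccc(O[Si](C)(C)C(C)(C)C)cc1O[Si](C)(C)C(C)(C)C)c1ccc(O[Si](C)(C)C(C)(C)C)cc1O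
F5 | step 13 | {2-hydroxy-4-[(TBS)oxy]phenyl}[(1R,2R,6S)-2-{5-bromo-2,4-bis[(TBS)oxy]phenyl}-6-{2,4-bis[(TBS)oxy]phenyl}-4-methylcyclohex-3-en-1-yl]methanone | CC1=C[C@@H](c2cc(Br)c(O[Si](C)(C)C(C)(C)C)cc2O[Si](C)(C)C(C)(C)C)[C@H](C(=O)c2ccc(O[Si](C)(C)C(C)(C)C)cc2O)[C@@H](c2ccc(O[Si](C)(C)C(C)(C)C)cc2O[Si](C)(C)C(C)(C)C)C1
F6 | step 10 | (Z)-1-{2,4-bis[(TBS)oxy]phenyl}-5-methyl-6-(trimethylsilyl)hex-5-en-2-yn-1-one | C[Si](C)(C)/C=C(C)\CC#CC(=O)c1ccc(O[Si](C)(C)C(C)(C)C)cc1O[Si](C)(C)C(C)(C)C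
F7 | step 10 | (2E,5Z)-1,3-bis{2,4-bis[(TBS)oxy]phenyl}-5-methyl-6-(trimethylsilyl)hexa-2,5-dien-1-one | C[Si](C)(C)/C=C(C)\C/C(=C\C(=O)c1ccc(O[Si](C)(C)C(C)(C)C)cc1O[Si](C)(C)C(C)(C)C)c1ccc(O[Si](C)(C)C(C)(C)C)cc1O[Si](C)(C)C(C)(C)C
F8 | step 14 | {2,4-bis[(TBS)oxy]phenyl}[(1R,2R,6S)-2-{2,4-bis[(TBS)oxy]-5-ethenylphenyl}-6-{2,4-bis[(TBS)oxy]phenyl}-4-methylcyclohex-3-en-1-yl]methanone | CC1=C[C@@H](c2cc(C=C)c(O[Si](C)(C)C(C)(C)C)cc2O[Si](C)(C)C(C)(C)C)[C@H](C(=O)c2ccc(O[Si](C)(C)C(C)(C)C)cc2O[Si](C)(C)C(C)(C)C)[C@@H](c2ccc(O[Si](C)(C)C(C)(C)C)cc2O[Si](C)(C)C(C)(C)C)C1
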